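Numbering: oxane ring O1, C2 (fully substituted, C–Me), C3 (CHOH), C4, C5 (CHBr), C6 (CMe2); cyclohexane ring C1' (on C2), C3' (CHCl), C4' (CBrMe).
Retrosynthesis cuts, in order: C4'–Br and C3'–Cl (back to a C3'=C4' alkene), then O1–C6 and C5–Br (back to a prenyl alkene and the C2 carbinol), then the inter-ring bond C1'–C2.
Enabling feature: C2 carries O1 and sits next to the C3 carbinol, so C2/C3 can be read as an opened oxirane. The oxirane C2–O bond is the leaving group for a strain-driven 1,2-shift of C1' from boron to C2, and the C2–B bond left behind becomes C2–O1.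
Forward: a C7 boronic ester (lithiation–borylation, then ring-closing metathesis, so the cyclohexene ring comes first) is joined to a C8 sulfinyl oxirane. The oxane ring follows by 6-endo bromoetherification, and the cyclohexane halogens come last.
Stereochemistry: C1' comes from a sparteine-mediated lithiation and C2/C3 from an Andersen sulfoxide, and the union transfers all three stereospecifically. C5 follows from a chair transition state. C3'/C4' are relayed from C1' by three successive trans-diaxial openings (bromonium, epoxide, chloronium).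

Key step: step 9

Assumption: the chlorination in step 5 leaves the spatial arrangement at sulfur unchanged, and the lithiated chloro sulfoxide 14 relays its sulfur configuration to C2 in step 7. The menthyl sulfinate enantiomer that furnishes (R)-C2 is the one used, because sulfur is excised in step 9 and only C2/C3 of 16 matter.

Step 1
Reactants: 1 4-methylpent-4-en-1-ol
Product: 2 4-methylpent-4-en-1-yl N,N-diisopropylcarbamate
Conditions: i-Pr2NC(O)Cl, Et3N, CH2Cl2, reflux
Reagents that add atoms: N,N-diisopropylcarbamoyl chloride CC(C)N(C(C)C)C(=O)Cl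
Why: Carbamoylation of a primary alcohol installs the directing and leaving group for the lithiation–borylation, and no stereocenter is formed.

Step 2
Reactants: 2 4-methylpent-4-en-1-yl N,N-diisopropylcarbamate; 3 allylboronic acid pinacol ester
Product: 6 (S)-2-(7-methylocta-1,7-dien-4-yl)-4,4,5,5-tetramethyl-1,3,2-dioxaborolane, via lithiated carbamate 4 (not isolated), via allyl boronate complex 5 (not isolated)
Conditions: s-BuLi, (+)-sparteine, Et2O, −78 °C; 3, −78 °C; MgBr2·OEt2, −78 °C to reflux
Reagents that add atoms: none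
Why: In this lithiation–borylation, (+)-sparteine/s-BuLi removes the pro-R hydrogen, borylation goes with retention, and the 1,2-metalate rearrangement that expels the carbamate goes with inversion, which together set C1' as (S).

Step 3
Reactants: 6 (S)-2-(7-methylocta-1,7-dien-4-yl)-4,4,5,5-tetramethyl-1,3,2-dioxaborolane
Product: 7 (S)-2-(4-methylcyclohex-3-en-1-yl)-4,4,5,5-tetramethyl-1,3,2-dioxaborolane
Conditions: second-generation Grubbs catalyst RuCl2(=CHPh)(PCy3)(H2IMes) (cat.), CH2Cl2, 40 °C
Reagents that add atoms: none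
Why: Ring-closing metathesis of a monosubstituted and a 1,1-disubstituted alkene closes the six-membered ring and places the trisubstituted C3'=C4' alkene, leaving the C–B stereocenter untouched.

Step 4
Reactants: 8 menthyl p-toluenesulfinate (one enantiomer); 9 ethylmagnesium bromide
Product: 10 ethyl p-tolyl sulfoxide
Conditions: toluene/Et2O, 0 °C; aqueous work-up
Reagents that add atoms: none
Why: In the Andersen sulfoxide synthesis the Grignard reagent displaces mentholate at sulfur with clean inversion, so the bought sulfinate fixes the sulfur configuration.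

Step 5
Reactants: 10 ethyl p-tolyl sulfoxide
Product: 11 1-chloroethyl p-tolyl sulfoxide, epimers at carbon
Conditions: NCS, K2CO3, CH2Cl2, rt
Reagents that add atoms: N-chlorosuccinimide O=C1CCC(=O)N1Cl
Why: α-Chlorination of a sulfoxide with NCS over carbonate keeps the sulfur stereocenter, and the new carbon center is irrelevant because it is planarised on lithiation in step 7.

Step 6
Reactants: 12 4-methylpent-3-en-1-ol
Product: 13 4-methylpent-3-enal
Conditions: Dess–Martin periodinane, CH2Cl2, 0 °C to rt; used at once
Reagents that add atoms: none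
Why: Dess–Martin oxidation under mild non-aqueous conditions should give the β,γ-unsaturated aldehyde without moving the alkene into conjugation.

Step 7
Reactants: 11 1-chloroethyl p-tolyl sulfoxide, of the handedness at sulfur that delivers (R)-C2; 13 4-methylpent-3-enal
Product: 15 (2R,3R)-2-chloro-6-methyl-2-(p-tolylsulfinyl)hept-5-en-3-ol, via lithiated chloro sulfoxide 14 (not isolated)
Conditions: LDA, THF, −78 °C; 13, −78 °C; aqueous work-up; chromatography
Reagents that add atoms: none
Why: In this addition of an α-chloro-α-sulfinyl carbanion to an aldehyde, sulfur controls C2, the carbinol center C3 is not controlled, and the (2R,3R) adduct is separated from its C3 epimer by chromatography.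

Step 8
Reactants: 15 (2R,3R)-2-chloro-6-methyl-2-(p-tolylsulfinyl)hept-5-en-3-ol
Product: 16 (2R,3R)-2-methyl-3-(3-methylbut-2-en-1-yl)-2-(p-tolylsulfinyl)oxirane (methyl cis and sulfinyl trans to the prenyl chain)
Conditions: t-BuOK, t-BuOH/THF, 0 °C to rt
Reagents that add atoms: none
Why: In this Darzens-type closure the C3 alkoxide displaces chloride by intramolecular SN2 with inversion at C2, and C3 is unchanged.

Step 9
Reactants: 7 (S)-2-(4-methylcyclohex-3-en-1-yl)-4,4,5,5-tetramethyl-1,3,2-dioxaborolane; 16 (2R,3R)-2-methyl-3-(3-methylbut-2-en-1-yl)-2-(p-tolylsulfinyl)oxirane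
Product: 20 (2R,3R)-6-methyl-2-[(1S)-4-methylcyclohex-3-en-1-yl]-3-(triethylsilyloxy)hept-5-en-2-ol, via lithiooxirane 17 (not isolated), via boronate complex 18 (not isolated), via tertiary boronic ester 19 (not isolated)
Conditions: t-BuLi added to 7 + 16, THF, −78 °C; TESOTf, −78 °C to rt; then H2O2, NaOH, THF/H2O, 0 °C to rt
Reagents that add atoms: triethylsilyl trifluoromethanesulfonate CC[Si](CC)(CC)OS(=O)(=O)C(F)(F)F; hydrogen peroxide OO
Why: tert-Butyllithium attacks the sulfur of 16 (sulfoxide–lithium exchange, retention at carbon) and the configurationally stable lithiooxirane 17 is captured at once by the vacant boron orbital of 7, again with retention, to give boronate 18; silylation of the oxirane oxygen by TESOTf then sets off a 1,2-metalate shift in which C1' moves from boron to C2 antiperiplanar to the breaking C2–O bond, driven by release of the oxirane strain, and alkaline peroxide finally exchanges boron on C2 for oxygen with retention. The closest known reaction type is the homologation of boronic esters with lithiated epoxides, fully substituted ones from sulfoxide–lithium exchange included, which gives 1,2-diols after oxidation. No ring is closed in this step and one ring, the oxirane, is opened. C1' keeps the configuration of 7 because a migrating carbon moves with retention, C2 results from inversion at the oxirane carbon followed by retentive C–B oxidation and is therefore dictated by 16, and C3 is carried over from 16 untouched. The step needs exchange at sulfur to outrun attack of t-BuLi on boron, capture of 17 to outrun carbenoid decay, and migration of carbon instead of pinacol oxygen: addition of t-BuLi to the premixed partners at −78 °C, the small pyramidal oxiranyl anion whose lithium lies trans to the prenyl chain, and the high migratory aptitude of a secondary alkyl group secure these. Silylation also blocks boron–Wittig type elimination of the β-oxido boronate and delivers C3–O protected next to a free C2–OH, which is the differentiation the next step needs.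

Step 10
Reactants: 20 (2R,3R)-6-methyl-2-[(1S)-4-methylcyclohex-3-en-1-yl]-3-(triethylsilyloxy)hept-5-en-2-ol
Product: 21 (2R,3R,5R)-5-bromo-2,6,6-trimethyl-2-[(1S)-4-methylcyclohex-3-en-1-yl]-3-(triethylsilyloxy)oxane
Conditions: 2,4,4,6-tetrabromocyclohexa-2,5-dienone (TBCO), MeNO2, 0 °C to rt, dark
Reagents that add atoms: 2,4,4,6-tetrabromocyclohexa-2,5-dienone O=C1C(Br)=CC(Br)(Br)C=C1Br
Why: In this bromoetherification the reversibly formed prenyl bromonium ion is captured by the C2–OH at the tertiary carbon C6 (Markovnikov, 6-endo, helped by the polar solvent and the inductive pull of C3–OSi on C5) through a chair with the cyclohexenyl group and bromine equatorial, which sets C5, while the ring-alkene bromonium ion has no well-placed internal nucleophile and reverts.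

Step 11
Reactants: 21 (2R,3R,5R)-5-bromo-2,6,6-trimethyl-2-[(1S)-4-methylcyclohex-3-en-1-yl]-3-(triethylsilyloxy)oxane
Product: 23 (2R,3R,5R)-5-bromo-2,6,6-trimethyl-2-[(1R,4S,6S)-1-methyl-7-oxabicyclo[4.1.0]heptan-4-yl]-3-(triethylsilyloxy)oxane, via bromohydrin 22 (not isolated)
Conditions: NBS, acetone/H2O, 0 °C; then K2CO3, MeOH, rt
Reagents that add atoms: water O; N-bromosuccinimide O=C1CCC(=O)N1Br (its bromine stays only in 22)
Why: Bromohydrin formation followed by base closure works because reversible bromonium formation funnels through the Markovnikov, trans-diaxial (Fürst–Plattner) opening by water on the half-chair locked by the equatorial C1' substituent, as is known for limonene, and antiperiplanar closure then gives the epoxide with oxygen cis to the C1' substituent.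

Step 12
Reactants: 23 (2R,3R,5R)-5-bromo-2,6,6-trimethyl-2-[(1R,4S,6S)-1-methyl-7-oxabicyclo[4.1.0]heptan-4-yl]-3-(triethylsilyloxy)oxane
Product: 24 (2R,3R,5R)-5-bromo-2-[(1S,3R,4R)-3-chloro-4-hydroxy-4-methylcyclohexyl]-2,6,6-trimethyl-3-(triethylsilyloxy)oxane
Conditions: LiCl, AcOH, THF, rt
Reagents that add atoms: lithium chloride [Li+].[Cl-]
Why: In this SN2 epoxide opening by halide under mild acid, trans-diaxial (Fürst–Plattner) attack on this epoxide isomer is possible only at the secondary and less hindered C3', so chlorine ends axial at C3' with inversion and the axial tertiary OH stays on C4'.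

Step 13
Reactants: 24 (2R,3R,5R)-5-bromo-2-[(1S,3R,4R)-3-chloro-4-hydroxy-4-methylcyclohexyl]-2,6,6-trimethyl-3-(triethylsilyloxy)oxane
Product: 26 (2R,3R,5R)-5-bromo-2-[(1S,3R,4R)-4-bromo-3-chloro-4-methylcyclohexyl]-2,6,6-trimethyloxan-3-ol (target), via triethylsilyl ether 25 (not isolated)
Conditions: TMSBr, CH2Cl2, −40 to 0 °C; then MeOH, 0 °C
Reagents that add atoms: bromotrimethylsilane C[Si](C)(C)Br
Why: In this SN1-type conversion of a tertiary alcohol into the bromide with neighbouring-group participation, the axial C3'–Cl antiperiplanar to the leaving group bridges to a chloronium ion that bromide opens at the tertiary carbon from the opposite face (Markovnikov and diaxial, net retention at C4'), and the acidic methanol quench then cleaves the triethylsilyl ether.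

Compound list
1 | 4-methylpent-4-en-1-ol | C=C(C)CCCO | starting material
2 | 4-methylpent-4-en-1-yl N,N-diisopropylcarbamate | C=C(C)CCCOC(=O)N(C(C)C)C(C)C | intermediate
3 | allylboronic acid pinacol ester | C=CCB1OC(C)(C)C(C)(C)O1 | starting material
4 | (R)-1-lithio-4-methylpent-4-en-1-yl N,N-diisopropylcarbamate, (+)-sparteine complex | [Li][C@H](CCC(C)=C)OC(=O)N(C(C)C)C(C)C | intermediate
5 | lithium allyl[(R)-1-(diisopropylcarbamoyloxy)-4-methylpent-4-en-1-yl] pinacol boronate | [Li+].C=CC[B-]1(OC(C)(C)C(C)(C)O1)[C@H](CCC(C)=C)OC(=O)N(C(C)C)C(C)C | intermediate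
6 | (S)-2-(7-methylocta-1,7-dien-4-yl)-4,4,5,5-tetramethyl-1,3,2-dioxaborolane | CC1(C)OB(OC1(C)C)[C@H](CC=C)CCC(C)=C | intermediate
7 | (S)-2-(4-methylcyclohex-3-en-1-yl)-4,4,5,5-tetramethyl-1,3,2-dioxaborolane | CC1(C)OB(OC1(C)C)[C@H]2CCC(C)=CC2 | intermediate
8 | menthyl p-toluenesulfinate (crystalline diastereomer, one enantiomer; stereochemistry not shown here or at sulfur below) | CC(C)C1CCC(C)CC1OS(=O)c2ccc(C)cc2 | starting material
9 | ethylmagnesium bromide | CC[Mg]Br | starting material
10 | ethyl p-tolyl sulfoxide | CCS(=O)c1ccc(C)cc1 | intermediate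
11 | 1-chloroethyl p-tolyl sulfoxide, epimers at carbon | CC(Cl)S(=O)c1ccc(C)cc1 | intermediate
12 | 4-methylpent-3-en-1-ol | CC(C)=CCCO | starting material
13 | 4-methylpent-3-enal | CC(C)=CCC=O | intermediate
14 | 1-chloro-1-lithioethyl p-tolyl sulfoxide, carbanion carbon labile | [Li]C(C)(Cl)S(=O)c1ccc(C)cc1 | intermediate
15 | (2R,3R)-2-chloro-6-methyl-2-(p-tolylsulfinyl)hept-5-en-3-ol | Cc1ccc(cc1)S(=O)[C@](C)(Cl)[C@H](O)CC=C(C)C | intermediate
16 | (2R,3R)-2-methyl-3-(3-methylbut-2-en-1-yl)-2-(p-tolylsulfinyl)oxirane | Cc1ccc(cc1)S(=O)[C@@]2(C)O[C@@H]2CC=C(C)C | intermediate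
17 | (2S,3R)-2-lithio-2-methyl-3-(3-methylbut-2-en-1-yl)oxirane (lithium in the place of sulfur) | [Li][C@@]1(C)O[C@@H]1CC=C(C)C | intermediate
18 | lithium [(1S)-4-methylcyclohex-3-en-1-yl][(2S,3R)-2-methyl-3-(3-methylbut-2-en-1-yl)oxiran-2-yl] pinacol boronate | [Li+].CC1(C)O[B-](OC1(C)C)([C@H]2CCC(C)=CC2)[C@@]3(C)O[C@@H]3CC=C(C)C | intermediate
19 | 2-{(2S,3R)-6-methyl-2-[(1S)-4-methylcyclohex-3-en-1-yl]-3-(triethylsilyloxy)hept-5-en-2-yl}-4,4,5,5-tetramethyl-1,3,2-dioxaborolane | CC1(C)OB(OC1(C)C)[C@](C)([C@H]2CCC(C)=CC2)[C@H](O[Si](CC)(CC)CC)CC=C(C)C | intermediate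
20 | (2R,3R)-6-methyl-2-[(1S)-4-methylcyclohex-3-en-1-yl]-3-(triethylsilyloxy)hept-5-en-2-ol | O[C@](C)([C@H]1CCC(C)=CC1)[C@H](O[Si](CC)(CC)CC)CC=C(C)C | intermediate
21 | (2R,3R,5R)-5-bromo-2,6,6-trimethyl-2-[(1S)-4-methylcyclohex-3-en-1-yl]-3-(triethylsilyloxy)oxane | CC1(C)O[C@](C)([C@H]2CCC(C)=CC2)[C@H](O[Si](CC)(CC)CC)C[C@H]1Br | intermediate
22 | (2R,3R,5R)-5-bromo-2-[(1S,3R,4R)-3-bromo-4-hydroxy-4-methylcyclohexyl]-2,6,6-trimethyl-3-(triethylsilyloxy)oxane | CC1(C)O[C@](C)([C@H]2CC[C@@](C)(O)[C@H](Br)C2)[C@H](O[Si](CC)(CC)CC)C[C@H]1Br | intermediate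
23 | (2R,3R,5R)-5-bromo-2,6,6-trimethyl-2-[(1R,4S,6S)-1-methyl-7-oxabicyclo[4.1.0]heptan-4-yl]-3-(triethylsilyloxy)oxane | CC1(C)O[C@](C)([C@H]2CC[C@@]3(C)O[C@H]3C2)[C@H](O[Si](CC)(CC)CC)C[C@H]1Br | intermediate
24 | (2R,3R,5R)-5-bromo-2-[(1S,3R,4R)-3-chloro-4-hydroxy-4-methylcyclohexyl]-2,6,6-trimethyl-3-(triethylsilyloxy)oxane | CC1(C)O[C@](C)([C@H]2CC[C@@](C)(O)[C@H](Cl)C2)[C@H](O[Si](CC)(CC)CC)C[C@H]1Br | intermediate
25 | (2R,3R,5R)-5-bromo-2-[(1S,3R,4R)-4-bromo-3-chloro-4-methylcyclohexyl]-2,6,6-trimethyl-3-(triethylsilyloxy)oxane | CC1(C)O[C@](C)([C@H]2CC[C@@](C)(Br)[C@H](Cl)C2)[C@H](O[Si](CC)(CC)CC)C[C@H]1Br | intermediate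
26 | (2R,3R,5R)-5-bromo-2-[(1S,3R,4R)-4-bromo-3-chloro-4-methylcyclohexyl]-2,6,6-trimethyloxan-3-ol, CNP0151640.1 | CC1(C)O[C@](C)([C@H]2CC[C@@](C)(Br)[C@H](Cl)C2)[C@H](O)C[C@H]1Br | target

Total step count: 13. Longest linear sequence: 9 steps (4, 5, 7, 8, 9, 10, 11, 12, 13).

Steps most likely to fail

Step 9. Boronate formation between the fully substituted lithiooxirane and the secondary pinacol boronate may be slow. Carbenoid decay or protonation could then overtake capture, or the β-oxido boronate could eliminate before it is silylated. The fallback sets out from 7 and comes back at 20. It makes the inter-ring bond at a secondary carbenoid carbon and adds the methyl group afterwards. (R)-Epichlorohydrin is opened with 2-methylprop-1-enylmagnesium bromide (CuI cat.) to (R)-1-chloro-5-methylhex-4-en-2-ol F1, which NaOH closes to (R)-2-(3-methylbut-2-en-1-yl)oxirane F2. F2 is lithiated with lithium 2,2,6,6-tetramethylpiperidide trans to the side chain in the presence of 7. TESOTf and then alkaline peroxide give (1R,2R)-5-methyl-1-[(1S)-4-methylcyclohex-3-en-1-yl]-2-(triethylsilyloxy)hex-4-en-1-ol F3. Dess–Martin oxidation gives (2R)-5-methyl-1-[(1S)-4-methylcyclohex-3-en-1-yl]-2-(triethylsilyloxy)hex-4-en-1-one F4. MeLi in Et2O at −78 °C adds under Felkin–Anh control, anti to the C3–OSi bond, to give 20.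

Step 10. Capture of the bromonium ion may show poor regioselectivity (5-exo attack at C5 instead of 6-endo attack at C6), only modest facial selectivity, or participation of the silyl ether oxygen. The fallback sets out from 20 and comes back at 21. The cyclisation is run under kinetic conditions (NBS, CH2Cl2, 0 °C) to give the 5-exo product (2R,3R,5S)-5-(2-bromopropan-2-yl)-2-methyl-2-[(1S)-4-methylcyclohex-3-en-1-yl]-3-(triethylsilyloxy)oxolane F5. ZnBr2 in CH2Cl2 then ionises its tertiary bromide with participation of the ring oxygen. Bromide reopens the resulting bicyclic oxonium ion at C5 with inversion. This is the known ring expansion of 2-(1-haloalkyl)oxolanes to 3-halooxanes, and it gives 21.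

Step 13. Ionisation may end in proton loss instead of bromide capture, or stereochemical integrity at C4' may erode through an open cation. The di-tertiary oxane ether may open under acid, or the diaxial halogens may undergo thermal 1,2-interchange if the mixture warms. The fallback sets out from 24 and comes back at 25. It replaces substitution by elimination followed by Markovnikov hydrobromination. SOCl2 in pyridine at 0 °C removes the axial tertiary OH with the antiperiplanar axial C5'–H. This gives (2R,3R,5R)-5-bromo-2-[(1S,5R)-5-chloro-4-methylcyclohex-3-en-1-yl]-2,6,6-trimethyl-3-(triethylsilyloxy)oxane F6. HBr in AcOH/CH2Cl2 at −20 °C then protonates C5' and delivers bromide to C4' anti to the axial chlorine, giving 25, which the methanol treatment of step 13 converts into 26.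

Further compounds
F1 | step 9 | (R)-1-chloro-5-methylhex-4-en-2-ol | ClC[C@H](O)CC=C(C)C
F2 | step 9 | (R)-2-(3-methylbut-2-en-1-yl)oxirane | C1O[C@@H]1CC=C(C)C
F3 | step 9 | (1R,2R)-5-methyl-1-[(1S)-4-methylcyclohex-3-en-1-yl]-2-(triethylsilyloxy)hex-4-en-1-ol | O[C@H]([C@H]1CCC(C)=CC1)[C@H](O[Si](CC)(CC)CC)CC=C(C)C
F4 | step 9 | (2R)-5-methyl-1-[(1S)-4-methylcyclohex-3-en-1-yl]-2-(triethylsilyloxy)hex-4-en-1-one | O=C([C@H]1CCC(C)=CC1)[C@H](O[Si](CC)(CC)CC)CC=C(C)C
F5 | step 10 | (2R,3R,5S)-5-(2-bromopropan-2-yl)-2-methyl-2-[(1S)-4-methylcyclohex-3-en-1-yl]-3-(triethylsilyloxy)oxolane | O1[C@](C)([C@H]2CCC(C)=CC2)[C@H](O[Si](CC)(CC)CC)C[C@H]1C(C)(C)Br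
F6 | step 13 | (2R,3R,5R)-5-bromo-2-[(1S,5R)-5-chloro-4-methylcyclohex-3-en-1-yl]-2,6,6-trimethyl-3-(triethylsilyloxy)oxane | CC1(C)O[C@](C)([C@H]2CC=C(C)[C@H](Cl)C2)[C@H](O[Si](CC)(CC)CC)C[C@H]1Br
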